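**Plan**
1. Retrosynthetic cuts, in order: the C2 epimer and all O-benzyl bonds; the C2–C3 bond of the dihydrofuran ring (to a diaryl carbene at C3 and an O1–CH2–aryl ether); the C3=N bond of the carbene precursor (to an aryl bromide and a benzonitrile); the CH2–CH2 bond of the bibenzyl; the two aryl O–CH2 ether bonds.
2. Enabling feature: C3 is a diarylmethine between ring A and the 3,5-dioxygenated ring, so it can be a donor/donor carbene. C2 is an O1-bound benzylic CH whose 2,4-dioxygenated aryl makes the C–H hydridic and later lets C2–O1 ionize reversibly. C3a is flanked by two oxygens (O1 and the C4 oxygen), so ring A can carry two identical arylmethoxy arms and no choice between C–H bonds arises.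
3. Forward: double Mitsunobu etherification of a 2-bromoresorcinol ester, chain extension to the bibenzyl, Br/Li exchange and addition to the nitrile, imine-to-hydrazone exchange, ring closure (the dihydrofuran is the only ring made), hydrogenolysis, epimerization.
4. Stereochemistry: C3 (S) comes from the chiral Rh(II) catalyst in the ring closure, which gives the cis (2R,3S) ring. C2 is then funnelled to trans (2S,3S) by reversible C2–O1 ionization, with C3 as the fixed reference.

Key step: step 9

Remark: DBB = [2,4-bis(benzyloxy)phenyl]methyl; "DBB-oxy" is the corresponding arylmethoxy group.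
Assumption: The route is written for the enantiomer of Rh2(PTAD)4 that delivers the (3S) series.

**Step 1**
Reactants: 1 2,4-bis(benzyloxy)benzaldehyde
Product: 2 [2,4-bis(benzyloxy)phenyl]methanol
Conditions: NaBH4, MeOH–THF, 0 °C
Reagents that add atoms: none
Why: Borohydride reduction of an aryl aldehyde should give the benzylic alcohol cleanly, the benzyl ethers being inert; no stereocentre is formed.

**Step 2**
Reactants: 3 methyl 4-bromo-3,5-dihydroxybenzoate; 2 [2,4-bis(benzyloxy)phenyl]methanol (2.2 equiv)
Product: 4 methyl 4-bromo-3,5-bis(DBB-oxy)benzoate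
Conditions: PPh3, DIAD, THF, 0 °C → rt
Reagents that add atoms: none
Why: Twofold Mitsunobu etherification, in which the bromine-flanked phenols are acidic pronucleophiles and the neutral redox conditions activate the electron-rich benzylic alcohol without passing through its unstable halide.

**Step 3**
Reactants: 4 methyl 4-bromo-3,5-bis(DBB-oxy)benzoate
Product: 5 [4-bromo-3,5-bis(DBB-oxy)phenyl]methanol
Conditions: DIBAL-H, CH2Cl2, −78 → 0 °C; Rochelle salt work-up
Reagents that add atoms: none
Why: DIBAL-H reduction of a benzoate to the benzylic alcohol should leave the aryl bromide and all benzylic ethers untouched.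

**Step 4**
Reactants: 5 [4-bromo-3,5-bis(DBB-oxy)phenyl]methanol
Product: 6 2-bromo-5-(bromomethyl)-1,3-bis(DBB-oxy)benzene
Conditions: CBr4, PPh3, CH2Cl2, 0 °C
Reagents that add atoms: carbon tetrabromide, BrC(Br)(Br)Br
Why: Appel bromination converts the primary benzylic alcohol into the bromide under essentially neutral conditions that the acid-labile 2,4-dialkoxybenzyl ethers should survive.

**Step 5**
Reactants: 7 4-(benzyloxy)benzyl chloride; 6 2-bromo-5-(bromomethyl)-1,3-bis(DBB-oxy)benzene
Product: 9 2-bromo-1,3-bis(DBB-oxy)-5-{2-[4-(benzyloxy)phenyl]ethyl}benzene, via benzylic Grignard reagent 8 (not isolated)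
Conditions: 7, Mg, THF, 0 °C (slow addition); then 6, Li2CuCl4 (3 mol %), THF, −20 °C → rt
Reagents that add atoms: none
Why: Copper-catalysed benzyl–benzyl Grignard cross-coupling should forge the CH2–CH2 link of the bibenzyl directly at the saturated oxidation level, the doubly ortho-shielded aryl bromide being inert to the Grignard reagent at low temperature.

**Step 6**
Reactants: 10 3,5-dihydroxybenzonitrile
Product: 11 3,5-bis(benzyloxy)benzonitrile
Conditions: BnBr, K2CO3, DMF, 60 °C
Reagents that add atoms: benzyl bromide, BrCc1ccccc1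
Why: Williamson etherification of both phenols under carbonate base, the nitrile being inert.

**Step 7**
Reactants: 9 2-bromo-1,3-bis(DBB-oxy)-5-{2-[4-(benzyloxy)phenyl]ethyl}benzene; 11 3,5-bis(benzyloxy)benzonitrile
Product: 14 [2,6-bis(DBB-oxy)-4-{2-[4-(benzyloxy)phenyl]ethyl}phenyl][3,5-bis(benzyloxy)phenyl]methanimine (N–H ketimine), via aryllithium 12 (not isolated), via lithium ketimide 13 (not isolated)
Conditions: n-BuLi, THF, −78 °C; then 11, −78 → 0 °C; MeOH quench
Reagents that add atoms: none
Why: Bromine–lithium exchange at −78 °C fixes the metalation site (a directed lithiation would have to choose among several ring positions lying between two alkoxy groups), the aryllithium adds only once to the nitrile because the lithium ketimide is not electrophilic, and methanol quench should give the hindered, hydrolysis-resistant N–H ketimine.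

**Step 8**
Reactants: 14 N–H ketimine
Product: 15 {[2,6-bis(DBB-oxy)-4-{2-[4-(benzyloxy)phenyl]ethyl}phenyl][3,5-bis(benzyloxy)phenyl]methylidene}hydrazine (hydrazone, E/Z mixture)
Conditions: N2H4·H2O (excess), AcOH (cat.), EtOH–THF, 70 °C
Reagents that add atoms: hydrazine (used as the monohydrate), NN
Why: Transimination, in which the protonated N–H ketimine is far more electrophilic than the corresponding di-ortho-substituted ketone and should exchange with excess hydrazine with loss of ammonia; the E/Z mixture is inconsequential because the C=N geometry is erased in the diazo compound.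

**Step 9**
Reactants: 15 hydrazone
Product: 17 (2R,3S)-2-[2,4-bis(benzyloxy)phenyl]-3-[3,5-bis(benzyloxy)phenyl]-4-(DBB-oxy)-6-{2-[4-(benzyloxy)phenyl]ethyl}-2,3-dihydro-1-benzofuran (cis), via diaryldiazomethane 16 (not isolated)
Conditions: MnO2, CH2Cl2, 0 °C, filter; then Rh2(PTAD)4 (1 mol %, enantiomer giving (2R,3S)-17), CH2Cl2, −20 °C → rt, slow addition of 16
Reagents that add atoms: none
Why: MnO2 dehydrogenates the hydrazone to diaryldiazomethane 16, Rh(II) expels N2 to give a donor/donor carbenoid at the future C3, and this carbenoid takes the hydridic O–CH2 hydrogen of an ortho arylmethoxy arm through a hydride-shift-like transition state that collapses to the C2–C3 bond. The closest known reaction type is the enantioselective intramolecular C–H insertion of donor/donor rhodium carbenoids derived from 2-(benzyloxy)benzophenone hydrazones, which gives cis-2,3-diaryl-2,3-dihydrobenzofurans. The dihydrofuran ring closes as a five-membered ring by 1,5-insertion (carbenoid carbon onto the δ C–H through a five-centre transition state). C3 is controlled by the chiral PTAD ligand sphere, which differentiates the two faces of the carbenoid, while C2 follows C3 under substrate control because the migrating hydrogen and the new C–C bond are delivered on the same face, so the two aryl groups end up cis. The step needs site selectivity among many C–H bonds, and the substrate secures it: the two ortho arms are homotopic by rotation of ring A so either gives the same product, only their C–H bonds reach the carbenoid through a five-membered transition state, the 2,4-dialkoxyaryl group makes them the most hydridic, and no O–H or N–H bond is present. Low temperature and slow addition of 16 should keep azine formation down.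

**Step 10**
Reactants: 17 cis-(2R,3S) perbenzylated dihydrobenzofuran
Product: 18 (2R,3S)-2-(2,4-dihydroxyphenyl)-3-(3,5-dihydroxyphenyl)-6-[2-(4-hydroxyphenyl)ethyl]-2,3-dihydro-1-benzofuran-4-ol (cis)
Conditions: H2 (1 atm), 10% Pd/C, EtOAc–MeOH, rt
Reagents that add atoms: none
Why: Palladium-catalysed hydrogenolysis should cleave the seven primary O-benzyl groups and the spectator arylmethyl ether (released as 4-methylresorcinol) faster than the secondary, ring-constrained and shielded C2–O1 bond, and it does not touch C2 or C3, so the (2R,3S) configuration is carried through.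

**Step 11**
Reactants: 18 cis-(2R,3S) hexaphenol
Product: 19 (2S,3S)-2-(2,4-dihydroxyphenyl)-3-(3,5-dihydroxyphenyl)-6-[2-(4-hydroxyphenyl)ethyl]-2,3-dihydro-1-benzofuran-4-ol (trans; CNP0329616.1)
Conditions: TFA (cat.), MeCN (high dilution), rt, under argon
Reagents that add atoms: none
Why: Acid-catalysed epimerization of a cis-2-aryl-2,3-dihydrobenzofuran, in which heterolysis of the C2–O1 bond gives a cation stabilised as an ortho/para-quinone methide by the 2,4-dihydroxyphenyl group, both C2 epimers pass through this planar intermediate, and reclosure by either of the two equivalent ring A hydroxyls should favour the trans isomer with the aryl groups anti, C3 being untouched and dictating the (2S,3S) outcome.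

**Compound list**
1 | 2,4-bis(benzyloxy)benzaldehyde | O=Cc1ccc(OCc2ccccc2)cc1OCc1ccccc1 | starting material
2 | [2,4-bis(benzyloxy)phenyl]methanol | OCc1ccc(OCc2ccccc2)cc1OCc1ccccc1 | intermediate
3 | methyl 4-bromo-3,5-dihydroxybenzoate | COC(=O)c1cc(O)c(Br)c(O)c1 | starting material
4 | methyl 4-bromo-3,5-bis{[2,4-bis(benzyloxy)phenyl]methoxy}benzoate | COC(=O)c1cc(OCc2ccc(OCc3ccccc3)cc2OCc2ccccc2)c(Br)c(OCc2ccc(OCc3ccccc3)cc2OCc2ccccc2)c1 | intermediate
5 | (4-bromo-3,5-bis{[2,4-bis(benzyloxy)phenyl]methoxy}phenyl)methanol | OCc1cc(OCc2ccc(OCc3ccccc3)cc2OCc2ccccc2)c(Br)c(OCc2ccc(OCc3ccccc3)cc2OCc2ccccc2)c1 | intermediate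
6 | 2-bromo-5-(bromomethyl)-1,3-bis{[2,4-bis(benzyloxy)phenyl]methoxy}benzene | BrCc1cc(OCc2ccc(OCc3ccccc3)cc2OCc2ccccc2)c(Br)c(OCc2ccc(OCc3ccccc3)cc2OCc2ccccc2)c1 | intermediate
7 | 1-(benzyloxy)-4-(chloromethyl)benzene [4-(benzyloxy)benzyl chloride] | ClCc1ccc(OCc2ccccc2)cc1 | starting material
8 | [4-(benzyloxy)benzyl]magnesium chloride | Cl[Mg]Cc1ccc(OCc2ccccc2)cc1 | intermediate
9 | 2-bromo-1,3-bis{[2,4-bis(benzyloxy)phenyl]methoxy}-5-{2-[4-(benzyloxy)phenyl]ethyl}benzene | Brc1c(OCc2ccc(OCc3ccccc3)cc2OCc2ccccc2)cc(CCc2ccc(OCc3ccccc3)cc2)cc1OCc1ccc(OCc2ccccc2)cc1OCc1ccccc1 | intermediate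
10 | 3,5-dihydroxybenzonitrile | N#Cc1cc(O)cc(O)c1 | starting material
11 | 3,5-bis(benzyloxy)benzonitrile | N#Cc1cc(OCc2ccccc2)cc(OCc2ccccc2)c1 | intermediate
12 | (2,6-bis{[2,4-bis(benzyloxy)phenyl]methoxy}-4-{2-[4-(benzyloxy)phenyl]ethyl}phenyl)lithium | [Li]c1c(OCc2ccc(OCc3ccccc3)cc2OCc2ccccc2)cc(CCc2ccc(OCc3ccccc3)cc2)cc1OCc1ccc(OCc2ccccc2)cc1OCc1ccccc1 | intermediate
13 | N-lithio derivative of ketimine 14 (lithium ketimide) | [Li]N=C(c1cc(OCc2ccccc2)cc(OCc2ccccc2)c1)c1c(OCc2ccc(OCc3ccccc3)cc2OCc2ccccc2)cc(CCc2ccc(OCc3ccccc3)cc2)cc1OCc1ccc(OCc2ccccc2)cc1OCc1ccccc1 | intermediate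
14 | 1-(2,6-bis{[2,4-bis(benzyloxy)phenyl]methoxy}-4-{2-[4-(benzyloxy)phenyl]ethyl}phenyl)-1-[3,5-bis(benzyloxy)phenyl]methanimine | N=C(c1cc(OCc2ccccc2)cc(OCc2ccccc2)c1)c1c(OCc2ccc(OCc3ccccc3)cc2OCc2ccccc2)cc(CCc2ccc(OCc3ccccc3)cc2)cc1OCc1ccc(OCc2ccccc2)cc1OCc1ccccc1 | intermediate
15 | hydrazone of the corresponding diaryl ketone, [(2,6-bis{[2,4-bis(benzyloxy)phenyl]methoxy}-4-{2-[4-(benzyloxy)phenyl]ethyl}phenyl)(3,5-bis(benzyloxy)phenyl)methylidene]hydrazine (E/Z mixture, C=N geometry not specified) | NN=C(c1cc(OCc2ccccc2)cc(OCc2ccccc2)c1)c1c(OCc2ccc(OCc3ccccc3)cc2OCc2ccccc2)cc(CCc2ccc(OCc3ccccc3)cc2)cc1OCc1ccc(OCc2ccccc2)cc1OCc1ccccc1 | intermediate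
16 | 2-{[3,5-bis(benzyloxy)phenyl](diazo)methyl}-1,3-bis{[2,4-bis(benzyloxy)phenyl]methoxy}-5-{2-[4-(benzyloxy)phenyl]ethyl}benzene | [N-]=[N+]=C(c1cc(OCc2ccccc2)cc(OCc2ccccc2)c1)c1c(OCc2ccc(OCc3ccccc3)cc2OCc2ccccc2)cc(CCc2ccc(OCc3ccccc3)cc2)cc1OCc1ccc(OCc2ccccc2)cc1OCc1ccccc1 | intermediate
17 | (2R,3S)-2-[2,4-bis(benzyloxy)phenyl]-3-[3,5-bis(benzyloxy)phenyl]-4-{[2,4-bis(benzyloxy)phenyl]methoxy}-6-{2-[4-(benzyloxy)phenyl]ethyl}-2,3-dihydro-1-benzofuran (cis) | C(c1ccccc1)Oc1ccc(CCc2cc(OCc4ccc(OCc5ccccc5)cc4OCc4ccccc4)c3c(c2)O[C@@H](c2ccc(OCc4ccccc4)cc2OCc2ccccc2)[C@H]3c2cc(OCc4ccccc4)cc(OCc4ccccc4)c2)cc1 | intermediate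
18 | (2R,3S)-2-(2,4-dihydroxyphenyl)-3-(3,5-dihydroxyphenyl)-6-[2-(4-hydroxyphenyl)ethyl]-2,3-dihydro-1-benzofuran-4-ol (cis) | Oc1ccc(CCc2cc(O)c3c(c2)O[C@@H](c2ccc(O)cc2O)[C@H]3c2cc(O)cc(O)c2)cc1 | intermediate
19 | (2S,3S)-2-(2,4-dihydroxyphenyl)-3-(3,5-dihydroxyphenyl)-6-[2-(4-hydroxyphenyl)ethyl]-2,3-dihydro-1-benzofuran-4-ol (trans) | Oc1ccc(CCc2cc(O)c3c(c2)O[C@H](c2ccc(O)cc2O)[C@H]3c2cc(O)cc(O)c2)cc1 | target

**Totals**
Total step count: 11. Longest linear sequence: 10 steps (1 → 2 → 4 → 5 → 6 → 9 → 14 → 15 → 17 → 18 → 19; step 6 lies on the side branch).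

**Steps most likely to fail, with fallbacks**

1) Step 9. The di-ortho-substituted aryl ring of the carbenoid is forced out of plane, so enantiofacial discrimination by the catalyst may be incomplete, and coupling of carbenoid with unreacted diazo compound to the azine may compete with insertion. The fallback gives up catalyst-controlled induction in favour of resolution. It sets out from hydrazone 15, which is oxidised to 16 as before. Compound 16 is then cyclised with achiral Rh2(OAc)4 under slow addition and high dilution to the racemic cis-dihydrobenzofuran. The racemate is resolved by preparative chromatography on a chiral stationary phase (SFC). The wanted antipode is 17, where the route is rejoined. The unwanted (2S,3R)-enantiomer of 17 F1 is set aside. Because C2 is later equilibrated, only the C3 configuration has to be secured by the separation.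

2) Step 10. Over-reduction may occur: the doubly activated benzylic C2–O1 bond of the ring may undergo hydrogenolysis alongside the benzyl ethers, opening the heterocycle. The fallback replaces reductive cleavage by Lewis-acid debenzylation. It sets out from 17, which is treated with excess BCl3 and pentamethylbenzene in CH2Cl2 at −78 °C and then quenched with MeOH. All benzyl groups and the spectator arm leave as cations that are captured by pentamethylbenzene. The hexaphenol should result as a C2-epimer mixture, since the Lewis acid also ionizes C2–O1 reversibly. The route is rejoined at 18, with any 19 already formed carried along, and step 11 completes the equilibration. No compound outside the compound list is made (F0).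

3) Step 11. Once the unprotected hexaphenol is ionized at C2, the cation may be intercepted intermolecularly by the resorcinol rings (oligomerization) or may lose H-3 to a triarylethene, which would erase C3. The fallback changes the order, so that C2 is equilibrated while the phenols are still masked. It sets out from 17, which is treated with TFA and 1,3,5-trimethoxybenzene in CH2Cl2 at 0 °C. The spectator arylmethyl ether is cleaved, its cation being scavenged by the trimethoxybenzene, and C2 equilibrates through C2–O1 ionization and reclosure. This should give (2S,3S)-2-[2,4-bis(benzyloxy)phenyl]-3-[3,5-bis(benzyloxy)phenyl]-6-{2-[4-(benzyloxy)phenyl]ethyl}-2,3-dihydro-1-benzofuran-4-ol F2. Hydrogenolysis of F2 (H2, Pd/C, EtOAc–MeOH, rt) then removes the five remaining benzyl groups and comes back to the route at 19.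

**Further compounds**
F1 | step 9 | (2S,3R)-2-[2,4-bis(benzyloxy)phenyl]-3-[3,5-bis(benzyloxy)phenyl]-4-{[2,4-bis(benzyloxy)phenyl]methoxy}-6-{2-[4-(benzyloxy)phenyl]ethyl}-2,3-dihydro-1-benzofuran (enantiomer of 17) | C(c1ccccc1)Oc1ccc(CCc2cc(OCc4ccc(OCc5ccccc5)cc4OCc4ccccc4)c3c(c2)O[C@H](c2ccc(OCc4ccccc4)cc2OCc2ccccc2)[C@@H]3c2cc(OCc4ccccc4)cc(OCc4ccccc4)c2)cc1
F0 | step 10 | none | none
F2 | step 11 | (2S,3S)-2-[2,4-bis(benzyloxy)phenyl]-3-[3,5-bis(benzyloxy)phenyl]-6-{2-[4-(benzyloxy)phenyl]ethyl}-2,3-dihydro-1-benzofuran-4-ol | C(c1ccccc1)Oc1ccc(CCc2cc(O)c3c(c2)O[C@H](c2ccc(OCc4ccccc4)cc2OCc2ccccc2)[C@H]3c2cc(OCc4ccccc4)cc(OCc4ccccc4)c2)cc1
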